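**Plan**

- Numbering: lactone ring O1–C2(=O)–C3–C4–C5, with C7 the benzylic carbon on C3. The enabling feature is that C2 is a single carbon on C3, and the C3–C7 pair can be carried as a styrenyl C=C homoallylic to the C5 hydroxyl. CO can then be handed to C3 from that oxygen, and the aldehyde closes ring O1–C2–C3–C4–C5.
- Retrosynthetic cuts, in order: the two aryl O–benzyl bonds; the C2 carbonyl back to the lactol; C2–C3 together with O1–C2 (removing CO and H2) to an open homoallylic alcohol; the C4–CH2Ar bond (enolate benzylation); the C3=C7 bond (Wittig).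
- Forward: the chain is joined first (C3=C7, then C4–benzyl, then release of the C5 alcohol). The only ring forms in the hydroformylation, and oxidation plus debenzylation finish the target.
- Stereochemistry: C4 comes from the (R)-4-benzyloxazolidin-2-one-controlled alkylation. C3 comes from the tethered, chair-like hydroformylation transition state (trans to C4) and is secured by base equilibration of the lactone to the trans isomer.

Key step: step 6

Assumption: the phenols are carried as benzyl ethers from the outset (4-(benzyloxy)-3-methoxybenzaldehyde and [3-(benzyloxy)-4-methoxyphenyl]methanol are commercial), so the Wittig base, the enolate chemistry and the silver oxidant never meet a free phenol.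

**Route**

Step 1
Reactants: 1 4-(benzyloxy)-3-methoxybenzaldehyde; 2 (2-carboxyethyl)triphenylphosphonium bromide
Product: 4 (E)-4-[4-(benzyloxy)-3-methoxyphenyl]but-3-enoic acid, via ylide carboxylate 3 (not isolated)
Conditions: 2, NaN(SiMe3)2 (2.2 equiv), THF, −78 °C; then 1, −78 °C to rt; 1 M HCl work-up
Reagents that add atoms: none
Why: Wittig olefination with the doubly deprotonated phosphonium salt, whose carboxylate-bearing ylide should give mainly the E-styrene with aromatic aldehydes; conjugation with the arene holds the alkene in the β,γ-position, and base extraction plus crystallisation should remove neutral by-products and any Z isomer.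

Step 2
Reactants: 4 (E)-4-[4-(benzyloxy)-3-methoxyphenyl]but-3-enoic acid; 5 (R)-4-benzyloxazolidin-2-one
Product: 7 (R)-4-benzyl-3-{(E)-4-[4-(benzyloxy)-3-methoxyphenyl]but-3-enoyl}oxazolidin-2-one, via mixed pivalic anhydride 6 (not isolated)
Conditions: t-BuCOCl, Et3N, THF, −20 °C; then LiCl, 5, −20 °C to rt
Reagents that add atoms: none
Why: N-acylation of the Evans auxiliary through the mixed pivalic anhydride under LiCl/Et3N activation, which avoids a lithiated oxazolidinone so that the base-sensitive β,γ-unsaturated acyl group should not slip into conjugation.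

Step 3
Reactants: 8 [3-(benzyloxy)-4-methoxyphenyl]methanol
Product: 9 2-(benzyloxy)-4-(bromomethyl)-1-methoxybenzene
Conditions: PBr3 (0.4 equiv), Et2O, 0 °C
Reagents that add atoms: phosphorus tribromide, BrP(Br)Br
Why: Standard conversion of a benzylic alcohol into its bromide (SN2 displacement on the bromophosphite); the electron-rich bromide is used at once without storage.

Step 4
Reactants: 7 (R)-4-benzyl-3-{(E)-4-[4-(benzyloxy)-3-methoxyphenyl]but-3-enoyl}oxazolidin-2-one; 9 2-(benzyloxy)-4-(bromomethyl)-1-methoxybenzene
Product: 11 (R)-4-benzyl-3-{(R,E)-2-[3-(benzyloxy)-4-methoxybenzyl]-4-[4-(benzyloxy)-3-methoxyphenyl]but-3-enoyl}oxazolidin-2-one, via sodium dienolate 10 (not isolated)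
Conditions: NaN(SiMe3)2 (1.0 equiv), THF, −78 °C; then 9, −78 to −45 °C; AcOH quench at −78 °C
Reagents that add atoms: none
Why: Evans asymmetric alkylation, in which the chelated (Z)-sodium enolate should react at its α-carbon with the reactive benzylic bromide on the face away from the auxiliary benzyl group and so set the new centre (future C4) as R; the cold quench limits proton exchange at the doubly activated α-position.

Step 5
Reactants: 11 (R)-4-benzyl-3-{(R,E)-2-[3-(benzyloxy)-4-methoxybenzyl]-4-[4-(benzyloxy)-3-methoxyphenyl]but-3-enoyl}oxazolidin-2-one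
Product: 12 (R,E)-2-[3-(benzyloxy)-4-methoxybenzyl]-4-[4-(benzyloxy)-3-methoxyphenyl]but-3-en-1-ol
Conditions: LiBH4, H2O (1 equiv), Et2O, 0 °C
Reagents that add atoms: none
Why: Reductive cleavage of the N-acyloxazolidinone (hydride attack at the exocyclic carbonyl) should give the primary alcohol without base-mediated epimerisation, leave the styrenyl alkene and the benzyl ethers untouched, and return auxiliary 5.

Step 6
Reactants: 12 (R,E)-2-[3-(benzyloxy)-4-methoxybenzyl]-4-[4-(benzyloxy)-3-methoxyphenyl]but-3-en-1-ol
Product: 14 (3R,4R)-3-[4-(benzyloxy)-3-methoxybenzyl]-4-[3-(benzyloxy)-4-methoxybenzyl]tetrahydrofuran-2-ol, via hydroxy aldehyde 13 (not isolated)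
Conditions: Rh(acac)(CO)2 (2 mol %), Ph2POMe (10 mol %), CO/H2 (1:1, 20 bar), 4 Å MS, THF, 40 °C
Reagents that add atoms: carbon monoxide, [C-]#[O+]
Why: Ph2POMe exchanges reversibly with the C5 hydroxyl of 12 (the sieves take up methanol), so the substrate becomes its own phosphinite ligand and the rhodium hydride held on phosphorus adds syn across C3=C7 through a six-membered chelate (Rh–P–O–C5–C4–C3) with rhodium on C3; CO insertion and hydrogenolysis of the acyl then give aldehyde 13 with the new C2–C3 bond, and exchange with fresh 12 frees it. The closest known reaction type is the branched-selective hydroformylation of homoallylic alcohols (terminal and 1,2-disubstituted alkenes) directed by a catalytic, reversibly bound phosphinite to give γ-lactols. Ring O1–C2–C3–C4–C5 closes spontaneously by 5-exo-trig addition of the C5 hydroxyl to the C2 aldehyde (hemiacetal formation). The new centre C3 is set by the alkene face taken up in the chair-like chelate, in which the C4 benzyl group lies pseudo-equatorial and C7 ends up trans to it; the anomeric centre C2 is left uncontrolled because step 7 removes it and also equilibrates C3. The step needs regioselectivity for C3 against the usual preference of styrenes for metalation at the benzylic carbon, which the short tether secures because delivery to C7 would demand a seven-membered chelate; it also needs hydroformylation to outrun hydrogenation and alkene migration toward C4, which the CO pressure, the low temperature and the conjugation of the alkene with the arene should ensure.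

Step 7
Reactants: 14 (3R,4R)-3-[4-(benzyloxy)-3-methoxybenzyl]-4-[3-(benzyloxy)-4-methoxybenzyl]tetrahydrofuran-2-ol
Product: 15 (3R,4R)-3-[4-(benzyloxy)-3-methoxybenzyl]-4-[3-(benzyloxy)-4-methoxybenzyl]dihydrofuran-2(3H)-one
Conditions: Ag2CO3 on Celite, toluene, 110 °C; filter; then DBU (0.2 equiv), toluene, 80 °C
Reagents that add atoms: none
Why: Fétizon oxidation should convert the lactol into the γ-lactone under neutral conditions that spare the benzyl ethers, and DBU-mediated enolisation at C3 then lets any cis isomer drain into the thermodynamically preferred trans-3,4-dibenzyl lactone while the non-enolisable C4 stays fixed.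

Step 8
Reactants: 15 (3R,4R)-3-[4-(benzyloxy)-3-methoxybenzyl]-4-[3-(benzyloxy)-4-methoxybenzyl]dihydrofuran-2(3H)-one
Product: 16 (3R,4R)-3-(4-hydroxy-3-methoxybenzyl)-4-(3-hydroxy-4-methoxybenzyl)dihydrofuran-2(3H)-one
Conditions: H2 (1 atm), 10% Pd/C, EtOAc–MeOH, rt
Reagents that add atoms: none
Why: Catalytic hydrogenolysis of the two aryl benzyl ethers under neutral conditions should free both phenols without touching the lactone or the C3 and C4 centres.

**Compound list**

1 | 4-(benzyloxy)-3-methoxybenzaldehyde | COc1cc(C=O)ccc1OCc1ccccc1 | starting material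
2 | (2-carboxyethyl)triphenylphosphonium bromide | OC(=O)CC[P+](c1ccccc1)(c1ccccc1)c1ccccc1.[Br-] | starting material
3 | sodium 3-(triphenyl-λ5-phosphanylidene)propanoate (ylide carboxylate) | [Na+].[O-]C(=O)CC=P(c1ccccc1)(c1ccccc1)c1ccccc1 | intermediate
4 | (E)-4-[4-(benzyloxy)-3-methoxyphenyl]but-3-enoic acid | COc1cc(/C=C/CC(=O)O)ccc1OCc1ccccc1 | intermediate
5 | (R)-4-benzyloxazolidin-2-one | O=C1N[C@H](Cc2ccccc2)CO1 | starting material
6 | (E)-4-[4-(benzyloxy)-3-methoxyphenyl]but-3-enoic pivalic anhydride | COc1cc(/C=C/CC(=O)OC(=O)C(C)(C)C)ccc1OCc1ccccc1 | intermediate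
7 | (R)-4-benzyl-3-{(E)-4-[4-(benzyloxy)-3-methoxyphenyl]but-3-enoyl}oxazolidin-2-one | COc1cc(/C=C/CC(=O)N2[C@H](Cc3ccccc3)COC2=O)ccc1OCc1ccccc1 | intermediate
8 | [3-(benzyloxy)-4-methoxyphenyl]methanol | COc1ccc(CO)cc1OCc1ccccc1 | starting material
9 | 2-(benzyloxy)-4-(bromomethyl)-1-methoxybenzene | COc1ccc(CBr)cc1OCc1ccccc1 | intermediate
10 | sodium (1Z,3E)-1-[(R)-4-benzyl-2-oxooxazolidin-3-yl]-4-[4-(benzyloxy)-3-methoxyphenyl]buta-1,3-dien-1-olate (sodium dienolate of 7) | [Na+].[O-]/C(=C\C=C\c1ccc(OCc2ccccc2)c(OC)c1)N1[C@H](Cc2ccccc2)COC1=O | intermediate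
11 | (R)-4-benzyl-3-{(R,E)-2-[3-(benzyloxy)-4-methoxybenzyl]-4-[4-(benzyloxy)-3-methoxyphenyl]but-3-enoyl}oxazolidin-2-one | COc1ccc(C[C@H](/C=C/c2ccc(OCc3ccccc3)c(OC)c2)C(=O)N2[C@H](Cc3ccccc3)COC2=O)cc1OCc1ccccc1 | intermediate
12 | (R,E)-2-[3-(benzyloxy)-4-methoxybenzyl]-4-[4-(benzyloxy)-3-methoxyphenyl]but-3-en-1-ol | COc1ccc(C[C@H](/C=C/c2ccc(OCc3ccccc3)c(OC)c2)CO)cc1OCc1ccccc1 | intermediate
13 | (2R,3R)-2-[4-(benzyloxy)-3-methoxybenzyl]-3-[3-(benzyloxy)-4-methoxybenzyl]-4-hydroxybutanal | COc1ccc(C[C@@H](CO)[C@H](C=O)Cc2ccc(OCc3ccccc3)c(OC)c2)cc1OCc1ccccc1 | intermediate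
14 | (3R,4R)-3-[4-(benzyloxy)-3-methoxybenzyl]-4-[3-(benzyloxy)-4-methoxybenzyl]tetrahydrofuran-2-ol (both C2 anomers) | COc1ccc(C[C@H]2COC(O)[C@@H]2Cc2ccc(OCc3ccccc3)c(OC)c2)cc1OCc1ccccc1 | intermediate
15 | (3R,4R)-3-[4-(benzyloxy)-3-methoxybenzyl]-4-[3-(benzyloxy)-4-methoxybenzyl]dihydrofuran-2(3H)-one | COc1ccc(C[C@H]2COC(=O)[C@@H]2Cc2ccc(OCc3ccccc3)c(OC)c2)cc1OCc1ccccc1 | intermediate
16 | (3R,4R)-3-(4-hydroxy-3-methoxybenzyl)-4-(3-hydroxy-4-methoxybenzyl)dihydrofuran-2(3H)-one | COc1ccc(C[C@H]2COC(=O)[C@@H]2Cc2ccc(O)c(OC)c2)cc1O | target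

**Step count and risks**

Total step count: 8.
Longest linear sequence: 7 steps (steps 1, 2, 4, 5, 6, 7, 8, starting from 1); step 3 is a one-step side branch.

Steps most likely to fail:

1. Step 6. The rhodium hydride may add with the metal at the benzylic carbon C7 despite the tether, the styrenyl alkene may simply be hydrogenated, or the double bond may migrate toward C4 and erase that centre. The fallback sets out from 12 and comes back at 15, replacing steps 6 and 7 by a radical carbonylative ring closure that forms the same C2–C3 bond and the same ring at the lactone oxidation level. 12 would be treated with COCl2 (toluene solution) and pyridine in CH2Cl2 at 0 °C to give (R,E)-2-[3-(benzyloxy)-4-methoxybenzyl]-4-[4-(benzyloxy)-3-methoxyphenyl]but-3-en-1-yl carbonochloridate F1. PhSeH and pyridine would then give O-{(R,E)-2-[3-(benzyloxy)-4-methoxybenzyl]-4-[4-(benzyloxy)-3-methoxyphenyl]but-3-en-1-yl} Se-phenyl carbonoselenoate F2. Slow addition of Bu3SnH and AIBN to F2 in benzene at 80 °C generates the alkoxycarbonyl radical, which should cyclise 5-exo onto C3 because the radical left at C7 is benzylic; hydrogen transfer from the stannane gives 15. The DBU treatment of step 7 is applied if a cis isomer is present. In this mode the polarity of the styrene supports the regiochemistry and no hydrogen gas is present.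

2. Step 4. The dienolate may react through its γ-carbon, the double bond may move into conjugation with the imide, and the new centre may lose configuration by proton transfer between product and enolate. The fallback sets out from 4 (using 9 and 5) and comes back at 11; it gives up asymmetric induction and uses the auxiliary only as a resolving handle. Acid 4 would be converted with LiN(i-Pr)2 (2.1 equiv, THF, −78 to 0 °C) into its dienediolate, a species that alkylates at the α-carbon, and 9 would give racemic (E)-2-[3-(benzyloxy)-4-methoxybenzyl]-4-[4-(benzyloxy)-3-methoxyphenyl]but-3-enoic acid F3. F3 is attached to 5 through its mixed pivalic anhydride as in step 2, and the two diastereomeric imides are separated by chromatography or crystallisation. 11 continues; its epimer (R)-4-benzyl-3-{(S,E)-2-[3-(benzyloxy)-4-methoxybenzyl]-4-[4-(benzyloxy)-3-methoxyphenyl]but-3-enoyl}oxazolidin-2-one F4 is set aside.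

3. Step 1. A sizeable share of Z-alkene may form, and the strong base may shift the double bond toward the carboxylate. The fallback sets out from 1 and comes back at 4. 1 would be methylenated (Ph3PCH3Br, KOt-Bu, THF, 0 °C) to 1-(benzyloxy)-4-ethenyl-2-methoxybenzene F5. Cross-metathesis of F5 with but-3-enoic acid (second-generation Hoveyda–Grubbs catalyst, CH2Cl2, 40 °C) should then give 4 as the thermodynamically favoured E isomer, with no strong base meeting the β,γ-unsaturated acid.

Further compounds
F1 | step 6 | (R,E)-2-[3-(benzyloxy)-4-methoxybenzyl]-4-[4-(benzyloxy)-3-methoxyphenyl]but-3-en-1-yl carbonochloridate | COc1ccc(C[C@H](/C=C/c2ccc(OCc3ccccc3)c(OC)c2)COC(Cl)=O)cc1OCc1ccccc1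
F2 | step 6 | O-{(R,E)-2-[3-(benzyloxy)-4-methoxybenzyl]-4-[4-(benzyloxy)-3-methoxyphenyl]but-3-en-1-yl} Se-phenyl carbonoselenoate | COc1ccc(C[C@H](/C=C/c2ccc(OCc3ccccc3)c(OC)c2)COC(=O)[Se]c2ccccc2)cc1OCc1ccccc1
F3 | step 4 | (E)-2-[3-(benzyloxy)-4-methoxybenzyl]-4-[4-(benzyloxy)-3-methoxyphenyl]but-3-enoic acid (racemic) | COc1ccc(CC(/C=C/c2ccc(OCc3ccccc3)c(OC)c2)C(=O)O)cc1OCc1ccccc1
F4 | step 4 | (R)-4-benzyl-3-{(S,E)-2-[3-(benzyloxy)-4-methoxybenzyl]-4-[4-(benzyloxy)-3-methoxyphenyl]but-3-enoyl}oxazolidin-2-one | COc1ccc(C[C@@H](/C=C/c2ccc(OCc3ccccc3)c(OC)c2)C(=O)N2[C@H](Cc3ccccc3)COC2=O)cc1OCc1ccccc1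
F5 | step 1 | 1-(benzyloxy)-4-ethenyl-2-methoxybenzene | COc1cc(C=C)ccc1OCc1ccccc1
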